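The side chain is numbered C1' (ylidene CH) to C13' (CH2 on the furan). The furanone ring is O1, C2 to C5.
Retrosynthetic cuts: O–CH3 at O4; C5'–C6' (B-alkyl Suzuki–Miyaura); C4'–C5' (made as C4'=C5' by Wittig methylenation of a C4' aldehyde); C1'–C2' (enantioselective redox-relay Heck alkenylation); and, inside the C6'–C13' iodide, C6'=C7' (iodo-Wittig) and C11'–C12' (B-alkyl Suzuki–Miyaura).
Forward: both rings are bought (3-methyltetronic acid, furan-3-carbaldehyde). The chain is joined in the order C1'–C2', C4'–C5', then C5'–C6' with the separately made furyl dienyl iodide, and O-demethylation ends the route.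
Enabling feature: C1' is the δ-carbon of the push–pull dienoate O=C2–C3=C4–C5=C1' of the furanone ring, so its enol triflate is an electron-poor alkenyl electrophile. C2' is followed by unbranched CH2 groups (C3', C4') whose hydrogens let palladium migrate from C3' to a terminal carbinol, and that carbinol (the helper) ends as the C4' aldehyde used to add C5'.
Stereochemistry: C2' (S) comes from a chiral pyridine-oxazoline ligand acting on two achiral partners. C5=C1' (Z) comes from the triflate, C6'=C7' (Z) from the iodo-Wittig reaction and C10'=C11' (E) from syn-carboalumination, and all three are carried through stereoretentive couplings.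

Key step: step 5

Assumption: the (S)-configured ligand is taken to deliver the alkenyl group to the Si face of C3 of (E)-but-2-en-1-ol. If the sense of induction is the opposite one, the (R)-ligand is used and nothing else changes.

Step 1
Reactants: 1 3-methyltetronic acid (4-hydroxy-3-methylfuran-2(5H)-one)
Product: 2 4-methoxy-3-methylfuran-2(5H)-one
Conditions: Me2SO4, K2CO3, acetone, reflux
Reagents that add atoms: dimethyl sulfate, COS(=O)(=O)OC
Why: Williamson-type O-alkylation of the tetronate anion at O4 should give the vinylogous methyl ester, which removes the acidic proton and leaves C5–H2 as the only acidic site for step 2.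

Step 2
Reactants: 2 4-methoxy-3-methylfuran-2(5H)-one
Product: 4 5-(hydroxymethylene)-4-methoxy-3-methylfuran-2(5H)-one, via lithium dienolate 3 (not isolated)
Conditions: LDA (1.1 equiv), THF, −78 °C; HCO2Me, −78 → 0 °C; aq HCl work-up
Reagents that add atoms: methyl formate, COC=O
Why: Deprotonation at C5 gives the 2-oxidofuran-type dienolate, whose crossed Claisen condensation with methyl formate (C-formylation) should install C1' at the aldehyde level, the product being held as its stabilised enolate until work-up.

Step 3
Reactants: 4 5-(hydroxymethylene)-4-methoxy-3-methylfuran-2(5H)-one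
Product: 5 (Z)-(3-methoxy-4-methyl-5-oxofuran-2(5H)-ylidene)methyl trifluoromethanesulfonate
Conditions: Tf2O, i-Pr2NEt, CH2Cl2, −78 °C
Reagents that add atoms: trifluoromethanesulfonic anhydride, O=S(=O)(OS(=O)(=O)C(F)(F)F)C(F)(F)F
Why: O-sulfonylation of the formyl enolate (enol triflate formation) should occur at the formyl oxygen, which carries most of the charge as in formyl esters, and on the side of ring O1 (Z), because the 3-methyl group turns the 4-O-methyl group toward C5 and blocks the E site.

Step 4
Reactants: 6 but-2-yn-1-ol
Product: 7 (E)-but-2-en-1-ol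
Conditions: LiAlH4, THF, reflux; aq work-up; distillation
Reagents that add atoms: none
Why: Hydroxyl-directed trans-hydroalumination of the propargylic alcohol followed by protonolysis should give the geometrically pure E-alkene, which is needed because E and Z alkenols lead to opposite enantiomers in step 5.

Step 5
Reactants: 5 (Z)-(3-methoxy-4-methyl-5-oxofuran-2(5H)-ylidene)methyl trifluoromethanesulfonate; 7 (E)-but-2-en-1-ol (1.5 equiv)
Product: 8 (3S,4Z)-4-(3-methoxy-4-methyl-5-oxofuran-2(5H)-ylidene)-3-methylbutanal
Conditions: Pd2(dba)3 (3 mol %), (S)-4-tert-butyl-2-[5-(trifluoromethyl)pyridin-2-yl]-4,5-dihydrooxazole (8 mol %), 3 Å MS, DMA, rt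
Reagents that add atoms: none
Why: Zerovalent palladium inserts into the C–O bond of the electron-poor enol triflate 5 with retention of the Z geometry, the cationic divalent alkenylpalladium–pyridine-oxazoline complex binds the alkene of 7, syn migratory insertion forms the C1'–C2' bond at C3 of the butenol, and β-hydride elimination toward the carbinol followed by re-insertion and loss of HOTf releases aldehyde 8 and zerovalent palladium. The closest known reaction type is the enantioselective redox-relay Heck alkenylation of acyclic alkenols with electron-poor alkenyl triflates under palladium/pyridine-oxazoline catalysis. No ring is closed. The new stereocentre is set in the insertion step by the tert-butyl group of the ligand, which lets only one face (Si at C3) of the geometrically pure E-alkene approach the Pd–alkenyl bond, so two achiral partners should give the S centre. Site selectivity (C3 over C2 of the butenol) is secured by the polarisation of the alkene by its CH2OH group and by the small methyl terminus, and the direction of β-hydride elimination (away from the new allylic C2'–H) is secured by the electron-withdrawing dienoate of the furanone ring, which makes that C–H less hydridic, and by the irreversible formation of the C=O group. The lactone, the vinylogous ester and the ylidene alkene should be spectators at room temperature without added base.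

Step 6
Reactants: 8 (3S,4Z)-4-(3-methoxy-4-methyl-5-oxofuran-2(5H)-ylidene)-3-methylbutanal
Product: 9 (5Z)-4-methoxy-3-methyl-5-[(2S)-2-methylpent-4-en-1-ylidene]furan-2(5H)-one
Conditions: Ph3PCH3Br, KHMDS, THF, 0 °C; then 8, −78 → 0 °C
Reagents that add atoms: methyltriphenylphosphonium bromide, C[P+](c1ccccc1)(c1ccccc1)c1ccccc1.[Br-]
Why: Wittig methylenation is much faster at the aldehyde than at the lactone or the vinylogous ester, adds C5', and at low temperature with about one equivalent of ylide should leave the weakly acidic C2'–H and hence the stereocentre untouched.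

Step 7
Reactants: 10 pent-4-yn-1-ol
Product: 12 (E)-5-iodo-4-methylpent-4-en-1-ol, via alkenylalane 11 (not isolated)
Conditions: Me3Al (3 equiv), Cp2ZrCl2 (0.25 equiv), CH2Cl2, 0 °C → rt; I2, THF, −30 → 0 °C; aq work-up
Reagents that add atoms: trimethylaluminium, C[Al](C)C; iodine, II
Why: Zirconium-catalysed syn-carboalumination (Negishi carboalumination) of the terminal alkyne places CH3 and Al on the same side, and iodinolysis with retention should give the E-iodide that carries the C10'=C11' geometry.

Step 8
Reactants: 13 furan-3-carbaldehyde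
Product: 14 3-vinylfuran
Conditions: Ph3PCH3Br, n-BuLi, THF, 0 °C; then 13, 0 °C → rt
Reagents that add atoms: methyltriphenylphosphonium bromide, C[P+](c1ccccc1)(c1ccccc1)c1ccccc1.[Br-]
Why: Wittig methylenation of the heteroaromatic aldehyde gives the vinylfuran, which is volatile and is therefore carried on as a titrated THF solution.

Step 9
Reactants: 14 3-vinylfuran; 12 (E)-5-iodo-4-methylpent-4-en-1-ol
Product: 16 (E)-7-(furan-3-yl)-4-methylhept-4-en-1-ol, via furylethyl-9-BBN 15 (not isolated)
Conditions: 9-BBN-H, THF, 0 °C → rt; then 12, PdCl2(dppf) (5 mol %), AsPh3, Cs2CO3, DMF–H2O, rt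
Reagents that add atoms: none
Why: Anti-Markovnikov hydroboration of the vinyl group with 9-BBN and B-alkyl Suzuki–Miyaura coupling with the alkenyl iodide, which proceeds with retention, should form C11'–C12' without touching the furan or the free alcohol.

Step 10
Reactants: 16 (E)-7-(furan-3-yl)-4-methylhept-4-en-1-ol
Product: 17 (E)-7-(furan-3-yl)-4-methylhept-4-enal
Conditions: Dess–Martin periodinane, CH2Cl2, 0 °C → rt
Reagents that add atoms: none
Why: Dess–Martin oxidation stops at the aldehyde under nearly neutral conditions that the furan and the trisubstituted alkene tolerate.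

Step 11
Reactants: 17 (E)-7-(furan-3-yl)-4-methylhept-4-enal
Product: 18 3-[(3E,7Z)-8-iodo-4-methylnona-3,7-dien-1-yl]furan
Conditions: EtPPh3I, n-BuLi, THF, rt; I2, −78 °C; NaHMDS, −20 °C; then 17, −20 °C
Reagents that add atoms: ethyltriphenylphosphonium iodide, CC[P+](c1ccccc1)(c1ccccc1)c1ccccc1.[I-]; iodine, II
Why: The Stork–Zhao-type Wittig reaction of the α-iodo ylide Ph3P=C(I)CH3 with an unbranched aldehyde is kinetically Z-selective (iodine cis to the chain) and should set the C6'=C7' geometry.

Step 12
Reactants: 9 (5Z)-4-methoxy-3-methyl-5-[(2S)-2-methylpent-4-en-1-ylidene]furan-2(5H)-one; 18 3-[(3E,7Z)-8-iodo-4-methylnona-3,7-dien-1-yl]furan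
Product: 20 (5Z)-5-[(2S,6Z,10E)-13-(furan-3-yl)-2,6,10-trimethyltrideca-6,10-dien-1-ylidene]-4-methoxy-3-methylfuran-2(5H)-one, via B-alkyl-9-BBN 19 (not isolated)
Conditions: 9-BBN-H, THF, 0 °C → rt; then 18, PdCl2(dppf) (5 mol %), AsPh3, Cs2CO3, DMF–H2O, rt
Reagents that add atoms: none
Why: 9-BBN hydroborates only the monosubstituted C4'=C5' alkene (the ylidene and ring alkenes are more highly substituted and electron-poor), and the B-alkyl Suzuki–Miyaura coupling with the Z-iodide proceeds with retention at room temperature, so C5'–C6' should form with all alkene geometries and the C2' centre intact.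

Step 13
Reactants: 20 (5Z)-5-[(2S,6Z,10E)-13-(furan-3-yl)-2,6,10-trimethyltrideca-6,10-dien-1-ylidene]-4-methoxy-3-methylfuran-2(5H)-one
Product: 21 (5Z)-5-[(2S,6Z,10E)-13-(furan-3-yl)-2,6,10-trimethyltrideca-6,10-dien-1-ylidene]-4-hydroxy-3-methylfuran-2(5H)-one (target)
Conditions: NaSEt, DMF, rt → 50 °C; then cold 1 M HCl
Reagents that add atoms: none
Why: SN2 attack of the soft thiolate on the O-methyl carbon of the vinylogous ester (nucleophilic demethylation) releases the tetronate anion, a good leaving group, and the thiolate is too weak a base to remove C2'–H, so acidification should give the target with its S centre unchanged.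

Compound list
1 | 3-methyltetronic acid (4-hydroxy-3-methylfuran-2(5H)-one) | CC1=C(O)COC1=O | starting material
2 | 4-methoxy-3-methylfuran-2(5H)-one | CC1=C(OC)COC1=O | intermediate
3 | lithium 4-methoxy-3-methylfuran-2-olate (lithium dienolate of 2) | Cc1c(OC)coc1[O-].[Li+] | intermediate
4 | 5-(hydroxymethylene)-4-methoxy-3-methylfuran-2(5H)-one (enol of the 5-carbaldehyde, E/Z labile) | CC1=C(OC)C(=CO)OC1=O | intermediate
5 | (Z)-(3-methoxy-4-methyl-5-oxofuran-2(5H)-ylidene)methyl trifluoromethanesulfonate | CC1=C(OC)/C(=C/OS(=O)(=O)C(F)(F)F)OC1=O | intermediate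
6 | but-2-yn-1-ol | CC#CCO | starting material
7 | (E)-but-2-en-1-ol | C/C=C/CO | intermediate
8 | (3S,4Z)-4-(3-methoxy-4-methyl-5-oxofuran-2(5H)-ylidene)-3-methylbutanal | CC1=C(OC)/C(=C/[C@@H](C)CC=O)OC1=O | intermediate
9 | (5Z)-4-methoxy-3-methyl-5-[(2S)-2-methylpent-4-en-1-ylidene]furan-2(5H)-one | CC1=C(OC)/C(=C/[C@@H](C)CC=C)OC1=O | intermediate
10 | pent-4-yn-1-ol | C#CCCCO | starting material
11 | dimethylaluminium (E)-5-(dimethylalumanyl)-4-methylpent-4-en-1-olate | C[Al](C)OCCC/C(C)=C/[Al](C)C | intermediate
12 | (E)-5-iodo-4-methylpent-4-en-1-ol | OCCC/C(C)=C/I | intermediate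
13 | furan-3-carbaldehyde | O=Cc1ccoc1 | starting material
14 | 3-vinylfuran | C=Cc1ccoc1 | intermediate
15 | 9-[2-(furan-3-yl)ethyl]-9-borabicyclo[3.3.1]nonane | C(Cc1ccoc1)B1C2CCCC1CCC2 | intermediate
16 | (E)-7-(furan-3-yl)-4-methylhept-4-en-1-ol | OCCC/C(C)=C/CCc1ccoc1 | intermediate
17 | (E)-7-(furan-3-yl)-4-methylhept-4-enal | O=CCC/C(C)=C/CCc1ccoc1 | intermediate
18 | 3-[(3E,7Z)-8-iodo-4-methylnona-3,7-dien-1-yl]furan | I/C(C)=C\CC/C(C)=C/CCc1ccoc1 | intermediate
19 | (5Z)-5-[(2S)-5-(9-borabicyclo[3.3.1]nonan-9-yl)-2-methylpentylidene]-4-methoxy-3-methylfuran-2(5H)-one | CC1=C(OC)/C(=C/[C@@H](C)CCCB2C3CCCC2CCC3)OC1=O | intermediate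
20 | (5Z)-5-[(2S,6Z,10E)-13-(furan-3-yl)-2,6,10-trimethyltrideca-6,10-dien-1-ylidene]-4-methoxy-3-methylfuran-2(5H)-one | CC1=C(OC)/C(=C/[C@@H](C)CCC/C(C)=C\CC/C(C)=C/CCc2ccoc2)OC1=O | intermediate
21 | (5Z)-5-[(2S,6Z,10E)-13-(furan-3-yl)-2,6,10-trimethyltrideca-6,10-dien-1-ylidene]-4-hydroxy-3-methylfuran-2(5H)-one | CC1=C(O)/C(=C/[C@@H](C)CCC/C(C)=C\CC/C(C)=C/CCc2ccoc2)OC1=O | target

Total step count: 13. Longest linear sequence: 7 steps (1, 2, 3, 5, 6, 12, 13).

Steps most likely to fail

Step 5. The triflate may solvolyse before oxidative addition. Facial selectivity may be poor with the small methyl terminus. β-Hydride elimination may run toward the new allylic C–H and give a conjugated triene, or the acid released may acetalise the aldehyde.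
The fallback forms the same bond by a stereoretentive cross-coupling of a configurationally defined secondary alkylzinc reagent. It sets out from 5 and comes back at 9. Commercial (R)-pent-4-en-2-ol is converted by an Appel reaction (I2, PPh3, imidazole, inversion) into (S)-4-iodopent-1-ene F1. Iodine–lithium exchange with t-BuLi in pentane–ether at −100 °C gives, with retention, (S)-pent-4-en-2-yllithium F2. This is trapped at once with Me3SiCH2ZnBr·LiBr as (S)-pent-4-en-2-yl(trimethylsilylmethyl)zinc F3. Negishi coupling of F3 with 5 under [1,3-bis(2,6-di(pentan-3-yl)phenyl)imidazol-2-ylidene](3-chloropyridine)PdCl2 in THF at −25 °C → rt should proceed with retention at both carbons and give 9 directly, so that steps 4 to 6 are not needed.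

Step 3. Sulfonylation may take place at the lactone carbonyl oxygen with aromatisation to a furyl triflate, or the Z preference may be low.
The fallback sets the geometry by elimination and changes the leaving group. It sets out from 2 and comes back at 8. Dienolate 3 is trapped with gaseous formaldehyde to give racemic 5-(hydroxymethyl)-4-methoxy-3-methylfuran-2(5H)-one F4. MsCl/Et3N gives (3-methoxy-4-methyl-5-oxo-2,5-dihydrofuran-2-yl)methyl methanesulfonate F5, and further Et3N eliminates it to 4-methoxy-3-methyl-5-methylenefuran-2(5H)-one F6. Addition of Br2 in CH2Cl2 gives 5-bromo-5-(bromomethyl)-4-methoxy-3-methylfuran-2(5H)-one F7. Dehydrobromination with Et3N should give, for the same steric reason as in step 3, (Z)-5-(bromomethylene)-4-methoxy-3-methylfuran-2(5H)-one F8. F8 is then used in place of 5 under the catalyst of step 5, with AgOTf (1.1 equiv) as halide scavenger to reach the same cationic alkenylpalladium species, and gives 8.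

Step 11. The iodo ylide may be lost by protonation or deiodination, the Z selectivity may erode, and traces of free iodine may attack the furan.
The fallback builds the same trisubstituted alkenyl halide by selective substitution of a 1,1-dihalide. It sets out from 17 and comes back at 20. A Corey–Fuchs reaction (CBr4, PPh3, CH2Cl2, 0 °C) gives 3-[(3E)-8,8-dibromo-4-methylocta-3,7-dien-1-yl]furan F9. Trans-selective Negishi monomethylation (Me2Zn, PdCl2(DPEphos), THF, rt) replaces only the bromine trans to the chain and should give 3-[(3E,7Z)-8-bromo-4-methylnona-3,7-dien-1-yl]furan F10. F10 takes the place of 18 in step 12.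

Further compounds
F1 | step 5 | (S)-4-iodopent-1-ene | I[C@@H](C)CC=C
F2 | step 5 | (S)-pent-4-en-2-yllithium | [Li][C@@H](C)CC=C
F3 | step 5 | (S)-pent-4-en-2-yl(trimethylsilylmethyl)zinc | C[Si](C)(C)C[Zn][C@@H](C)CC=C
F4 | step 3 | 5-(hydroxymethyl)-4-methoxy-3-methylfuran-2(5H)-one (racemic) | CC1=C(OC)C(CO)OC1=O
F5 | step 3 | (3-methoxy-4-methyl-5-oxo-2,5-dihydrofuran-2-yl)methyl methanesulfonate (racemic) | CC1=C(OC)C(COS(C)(=O)=O)OC1=O
F6 | step 3 | 4-methoxy-3-methyl-5-methylenefuran-2(5H)-one | CC1=C(OC)C(=C)OC1=O
F7 | step 3 | 5-bromo-5-(bromomethyl)-4-methoxy-3-methylfuran-2(5H)-one (racemic) | CC1=C(OC)C(Br)(CBr)OC1=O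
F8 | step 3 | (Z)-5-(bromomethylene)-4-methoxy-3-methylfuran-2(5H)-one | CC1=C(OC)/C(=C/Br)OC1=O
F9 | step 11 | 3-[(3E)-8,8-dibromo-4-methylocta-3,7-dien-1-yl]furan | BrC(Br)=CCC/C(C)=C/CCc1ccoc1
F10 | step 11 | 3-[(3E,7Z)-8-bromo-4-methylnona-3,7-dien-1-yl]furan | Br/C(C)=C\CC/C(C)=C/CCc1ccoc1
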